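**Numbering used throughout:** 1 methyl orsellinate; 2 its dimethyl ether; 3 hexanoyl chloride; 4 N-methoxy-N-methylhexanamide; 5 lithiated 2; 6 keto ester; 7 6,8-dimethoxy-3-pentylisocoumarin; 8 8-hydroxy-6-methoxy-3-pentylisocoumarin; 9 methyl 4-chloro-3-oxobutanoate; 10 aryloxy β-keto ester; 11 mono-silyl enol ether; 12 bis(silyloxy)diene; 13 methyl oct-2-ynoate; 14 cycloadduct; 15 ring B methyl ester; 16 target. Ring A is the benzo ring of the isocoumarin (C4a–C8a). Ring B is the benzoic acid ring (C1' carboxyl carbon, C2' OH, C3' H, C4' OH, C5' O-aryl, C6' pentyl).

## Analysis of the target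

Target 16 is a diaryl ether that joins a 6-hydroxy-3-pentylisocoumarin through the oxygen on C8 to a benzoic acid ring B in which five of six positions are substituted. It has no stereocentre and no stereogenic double bond, so the problem is one of regiochemistry and functional-group tolerance. The sensitive groups are the enol lactone, which alkoxide or hydroxide opens, and the 2,4-dihydroxy-6-alkylbenzoic acid, which decarboxylates on heating or prolonged acid contact. Three phenols also have to be told apart during the assembly. The hard part is the ether oxygen: on ring B it sits at C5' between the oxygenated C4' and the pentyl-bearing C6', and on ring A it sits at C8, peri to the lactone carbonyl. Both partners of a conventional aryl–oxygen coupling would therefore be hindered, and the chelated 8-phenol is also a weak nucleophile. The route rests on two observations. C6' and C1', with pentyl and carboxyl, are the two sp carbons of an oct-2-ynoate. C2'–C5', oxygenated at C2', C4' and C5', are the carbon chain of a 4-aryloxy-3-oxobutanoate. Ring B can therefore be built around the ether oxygen by a Diels–Alder reaction after that oxygen has been attached to C8 by an ordinary alkylation.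

## Retrosynthetic reasoning

**16 to 15.** The last disconnection cuts two O–CH3 bonds, the 6-methyl ether on ring A and the methyl ester on C1'. Methyl is the smallest group that survives lithiation, Lewis acids, silylation and heating, and one boron trihalide treatment should remove both. The forward reaction has to spare the lactone and the diaryl ether and must not decarboxylate the acid.

**15 to 12 and 13.** Ring B is cut at C5'–C6' and C1'–C2'. This is the only pair of bonds whose cleavage leaves the carboxyl and pentyl carbons together as the triple bond of 13 and puts all three ring oxygens on the four-carbon diene 12. The gain is that the most congested ring and all six of its substituents arise in one step, already at the aromatic oxidation level after elimination from cycloadduct 14. The forward reaction must join the aryloxy-bearing diene terminus to the pentyl-bearing alkyne carbon and not the reverse.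

**12 to 10.** Diene 12 is the bis-enol silyl ether of β-keto ester 10, so the two O–Si bonds are removed. The forward reaction is a double enolisation that passes through mono-silyl enol ether 11 and has to place the aryloxy group on the outside of the diene.

**10 to 8 and 9.** The O–CH2 bond between the C8 oxygen and the keto ester chain is cut. This turns the diaryl ether problem into the displacement of a primary chloride in 9 by the phenoxide of 8. The forward reaction has to alkylate the chelated 8-hydroxyl without opening the lactone.

**8 to 7.** The 8-hydroxyl is traced back to a methyl ether. The 8-methoxy group of 7 is peri to the lactone carbonyl and can be removed selectively by chelation-directed Lewis acid cleavage, so both ring A oxygens can be carried as methyl ethers and differentiated late.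

**7 to 6.** The lactone C1–O2 bond is opened to keto ester 6. The forward reaction is an enol lactonisation in which the ketone enol oxygen displaces the ester methoxy group.

**6 to 2 and 4.** The bond between C4 and C3 of the isocoumarin, that is the benzylic carbon and the ketone carbon of 6, is cut. The ortho-methyl group of 2 is acidified by the ester and can be lithiated laterally to 5. Amide 4 is chosen as acyl donor because its adduct holds at the ketone stage.

**2 to 1, and 4 to 3.** Both are functional-group changes on commercial materials: O-methylation of 1, and conversion of acid chloride 3 into the amide.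

## Alternatives that were turned down

**Alternative 1: aryne insertion into a malonate.**
- Disconnection: the two carbon substituents of ring A (bonds C4a–C4 and C8a–C1) are taken off an aryne that already carries the ring B aryloxy group.
- Forward key step: a fluoride source releases a 3-aryloxy-5-methoxybenzyne from silyl triflate A2. The enolate of dimethyl malonate A3 adds at the aryne carbon meta to the aryloxy group, the aryl anion closes onto an ester carbonyl, and the four-membered alkoxide fragments. The net result is insertion of the aryne into a C–C bond to give homophthalate A1.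
- For: the regiochemistry follows from the distortion of an alkoxy-substituted aryne, the conditions are mild, and homophthalates are established isocoumarin precursors.
- Against: the diaryl ether must already exist in A2, so the hindered bond from oxygen to C5' still has to be made by an aryl–oxygen coupling. A2 also needs adjacent silyl and triflate groups on a 1,2,3,5-tetrasubstituted ring. After A1, the pyranone has to be built by acylating the benzylic carbon in the presence of three methyl esters, and four O-methyl groups have to be removed at the end.
- Comparison: the insertion is stronger on predictability than a thermally demanding cycloaddition. It forms no ring, however, and leaves ring B, the ether bond and the lactone closure to other steps. The chosen strategy makes the ether bond by alkylation and builds the congested ring in the key step, at the price of a less secure key step.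

**Alternative 2: Michael–Dieckmann annulation on an aryloxy enone.**
- Disconnection: ring B at C1'–C6' and C2'–C3', with aromatisation by oxidation.
- Forward key step: under an alkoxide base, the anion of A3 adds to C4 of enone A5 (which becomes C6'). The methyl ketone enolate then closes onto a malonate ester to a six-membered dione, and a copper dihalide added to the same flask dehydrogenates it to resorcylate A4.
- For: the enone–malonate annulation is the standard way to 6-alkylresorcylates, needs no moisture-sensitive diene, and again introduces the ether oxygen by alkylation. On reliability of the ring-forming step it is as strong as or stronger than the chosen cycloaddition.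
- Against: the alkoxide would open the isocoumarin lactone, so ring A has to be carried as an ortho-alkynyl benzoate, as in A4. That adds a cross-coupling and a later lactone closure whose 6-endo versus 5-exo selectivity is not assured. The α-aryloxy group lowers the electrophilicity of A5, and A5 itself requires a regio- and geometry-controlled condensation. The oxidant must spare an electron-rich resorcinol and an alkyne from halogenation.
- Comparison: the chosen strategy reaches the aromatic oxidation level without an oxidant, under neutral conditions, with the isocoumarin already in place, and its end-game is shorter.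

**Alternative 3: fused bis-pyrone Diels–Alder with a ketene acetal.**
- Disconnection: ring A at C5–C4a and C6–C7, from the 2-pyranone ring of a pyrano[4,3-b]pyran-2,5-dione and a two-carbon ketene acetal.
- Forward key step: 1,1-dimethoxyethene A8 adds across C3 and C8a of bis-pyrone A7 in an inverse-demand cycloaddition. The bridging lactone is then lost as gas by retro-cycloaddition, and elimination of an alcohol aromatises ring A to give A6 with the 6-methoxy group in place.
- For: an electron-poor pyranone and an electron-rich ketene acetal are a well-matched pair, and the extrusion makes the step irreversible. This cycloaddition is probably intrinsically faster than the chosen one, and it forms ring A and the isocoumarin together.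
- Against: A7 needs a complete, hexasubstituted ring B phenol attached at C4 of the pyranone. Ring B therefore has to be made separately with an extra oxidation to place oxygen on C5', and the hindered phenol has to be introduced by addition–elimination. The aryloxy group of A7 is a vinylogous ester leaving group that a nucleophile can displace, and as a donor it lowers the electron demand of the diene. A6 carries three methyl ethers and a methyl ester to cleave.
- Comparison: the chosen strategy needs no preformed ring B, takes fewer steps and has only two O-methyl groups to remove at the end. In exchange it accepts a less well-matched cycloaddition.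

Key step: step 8

## Route

Assumption: diene 12 is drawn 1Z,3E; only the 1Z geometry at the aryloxy end (aryloxy on the outside of the s-cis diene) matters, because the ketene acetal geometry is lost when C2' becomes aromatic.

Step 1
Reactants: 1 methyl orsellinate (methyl 2,4-dihydroxy-6-methylbenzoate)
Product: 2 methyl 2,4-dimethoxy-6-methylbenzoate
Conditions: MeI (excess), K2CO3, acetone, reflux
Reagents that add atoms: iodomethane, CI
Why: Williamson O-methylation of both phenols; the chelated 2-hydroxyl reacts more slowly but should be driven to completion by excess iodomethane at reflux.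

Step 2
Reactants: 3 hexanoyl chloride
Product: 4 N-methoxy-N-methylhexanamide
Conditions: MeNH(OMe)·HCl, K2CO3, CH2Cl2/H2O, 0 °C to rt
Reagents that add atoms: N,O-dimethylhydroxylamine hydrochloride, CNOC.Cl
Why: Schotten–Baumann acylation of the amine by the acid chloride; the amide is the acyl donor for the Weinreb ketone synthesis in step 3.

Step 3
Reactants: 2 methyl 2,4-dimethoxy-6-methylbenzoate; 4 N-methoxy-N-methylhexanamide
Product: 6 methyl 2,4-dimethoxy-6-(2-oxoheptyl)benzoate, via lithiated toluate 5 (not isolated)
Conditions: LiN(iPr)2 (1.1 equiv), THF, −78 °C; then 4, −78 to 0 °C; cold 1 M HCl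
Reagents that add atoms: none
Why: Lateral lithiation of the ortho-methyl group, which the ester acidifies, gives the benzylic anion 5, and its addition to 4 gives a chelated tetrahedral adduct that releases the ketone only on acidic quench (Weinreb ketone synthesis). No enolisable ketone is therefore present while base remains, which should suppress over-addition and Claisen-type side reactions.

Step 4
Reactants: 6 methyl 2,4-dimethoxy-6-(2-oxoheptyl)benzoate
Product: 7 6,8-dimethoxy-3-pentyl-1H-isochromen-1-one
Conditions: p-TsOH·H2O (cat.), toluene, reflux, Dean–Stark
Reagents that add atoms: none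
Why: Acid-catalysed enol lactonisation: the aryl-conjugated enol of the ketone attacks the neighbouring ester through a six-membered transition state, and removal of methanol together with the conjugation gained in the isocoumarin should drive the closure.

Step 5
Reactants: 7 6,8-dimethoxy-3-pentyl-1H-isochromen-1-one
Product: 8 8-hydroxy-6-methoxy-3-pentyl-1H-isochromen-1-one
Conditions: BCl3 (1.5 equiv), CH2Cl2, −78 to 0 °C; H2O
Reagents that add atoms: none
Why: Chelation-directed ether cleavage: boron binds the lactone carbonyl and the peri 8-methoxy oxygen and chloride removes that methyl group by SN2, while the 6-methoxy group, which cannot chelate, should stay.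

Step 6
Reactants: 8 8-hydroxy-6-methoxy-3-pentyl-1H-isochromen-1-one; 9 methyl 4-chloro-3-oxobutanoate
Product: 10 methyl 4-[(6-methoxy-1-oxo-3-pentyl-1H-isochromen-8-yl)oxy]-3-oxobutanoate
Conditions: NaH (2.2 equiv), THF/DMF, 0 to 40 °C; cold 1 M HCl
Reagents that add atoms: none
Why: Williamson ether synthesis: one equivalent of base forms the phenoxide and the second converts 9 into its enolate, which masks the ketone and the acidic C2 hydrogens while the phenoxide displaces the primary chloride at C4. This is the standard way to 4-alkoxy- and 4-aryloxy-3-oxobutanoates.

Step 7
Reactants: 10 methyl 4-[(6-methoxy-1-oxo-3-pentyl-1H-isochromen-8-yl)oxy]-3-oxobutanoate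
Product: 12 6-methoxy-8-{[(1Z,3E)-4-methoxy-2,4-bis(trimethylsilyloxy)buta-1,3-dien-1-yl]oxy}-3-pentyl-1H-isochromen-1-one, via mono-silyl enol ether 11 (not isolated)
Conditions: Me3SiOTf (2.5 equiv), Et3N (3 equiv), Et2O, 0 °C to rt; pentane extraction under argon, used crude
Reagents that add atoms: trimethylsilyl trifluoromethanesulfonate, C[Si](C)(C)OS(=O)(=O)C(F)(F)F
Why: Soft enolisation of a 1,3-dicarbonyl compound to its 1,3-bis(silyloxy)diene: the first silylation gives enoate 11, and silylation of the ester oxygen then lets the amine remove a hydrogen from the aryloxymethylene group, which the adjacent oxygen acidifies. An α-oxygenated silyl enol ether is expected to place the aryloxy group cis to the silyloxy group, and the lactone has no enolisable position.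

Step 8
Reactants: 12 6-methoxy-8-{[(1Z,3E)-4-methoxy-2,4-bis(trimethylsilyloxy)buta-1,3-dien-1-yl]oxy}-3-pentyl-1H-isochromen-1-one; 13 methyl oct-2-ynoate
Product: 15 methyl 2,4-dihydroxy-5-[(6-methoxy-1-oxo-3-pentyl-1H-isochromen-8-yl)oxy]-6-pentylbenzoate, via cyclohexadiene cycloadduct 14 (not isolated)
Conditions: 13 (5 equiv), toluene, 110–130 °C, sealed tube; then 1 M HCl, THF, 0 °C to rt
Reagents that add atoms: none
Why: The electron-rich diene in its s-cis form adds to the triple bond of 13 in a normal-demand, concerted but asynchronous (4+2) cycloaddition, in which the bond from the aryloxy-bearing terminus to C3 of the ynoate (C5'–C6') runs ahead of the bond from the ketene acetal carbon to C2 (C1'–C2'). The closest known reaction type is the Diels–Alder reaction of 1-alkoxy-1,3-bis(silyloxy)buta-1,3-dienes with acetylenic esters followed by aromatisation to 2,4-dihydroxybenzoates. Ring B closes intermolecularly by this cycloaddition, both σ-bonds of the six-membered carbocycle forming in one step, and not by cyclisation of a chain. No stereocentre survives, since the two in 14 (cis from suprafacial addition) vanish on aromatisation. The step needs regioselectivity, and the substrate supplies it: three oxygen donors (two on the ketene acetal carbon, one on C3 of the diene) push electron density to the aryloxy-bearing terminus, which pairs with the electrophilic β-carbon of the ynoate, while the aryloxy oxygen is a weak opposing donor because its lone pair is shared with an acyl-substituted arene. C2' of 14 carries no hydrogen, so aromatisation can only take one oxygen substituent from C2' together with the hydrogen on C5', and the aryloxy group is kept; acidic work-up hydrolyses the silyl ethers and collapses the acetal with loss of methanol to the free 2'-hydroxyl. The C3=C4 bond of the isocoumarin is an enol-ether-like, conjugated alkene and should not compete as dienophile. Heat and excess 13 compensate for the deactivating β-alkyl group.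

Step 9
Reactants: 15 methyl 2,4-dihydroxy-5-[(6-methoxy-1-oxo-3-pentyl-1H-isochromen-8-yl)oxy]-6-pentylbenzoate
Product: 16 2,4-dihydroxy-5-[(6-hydroxy-1-oxo-3-pentyl-1H-isochromen-8-yl)oxy]-6-pentylbenzoic acid
Conditions: BBr3 (8 equiv), CH2Cl2, −78 °C to rt; ice-water, no heating on work-up
Reagents that add atoms: none
Why: Lewis acid-mediated SN2 dealkylation by bromide at the two O-methyl carbons, the aryl methyl ether and the boron-chelated salicylate-type methyl ester. The diaryl ether and the lactone offer no sp3 carbon on oxygen and should survive, and the excess reagent allows for the three free phenols.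

## Compound list

1 | methyl orsellinate (methyl 2,4-dihydroxy-6-methylbenzoate) | Cc1cc(O)cc(O)c1C(=O)OC | starting material
2 | methyl 2,4-dimethoxy-6-methylbenzoate | COC(=O)c1c(C)cc(OC)cc1OC | intermediate
3 | hexanoyl chloride | CCCCCC(=O)Cl | starting material
4 | N-methoxy-N-methylhexanamide | CCCCCC(=O)N(C)OC | intermediate
5 | methyl 2-(lithiomethyl)-4,6-dimethoxybenzoate (lithiated 2, drawn as the C-lithio form) | [Li]Cc1cc(OC)cc(OC)c1C(=O)OC | intermediate (not isolated)
6 | methyl 2,4-dimethoxy-6-(2-oxoheptyl)benzoate | CCCCCC(=O)Cc1cc(OC)cc(OC)c1C(=O)OC | intermediate
7 | 6,8-dimethoxy-3-pentyl-1H-isochromen-1-one | CCCCCc1cc2cc(OC)cc(OC)c2c(=O)o1 | intermediate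
8 | 8-hydroxy-6-methoxy-3-pentyl-1H-isochromen-1-one | CCCCCc1cc2cc(OC)cc(O)c2c(=O)o1 | intermediate
9 | methyl 4-chloro-3-oxobutanoate (methyl 4-chloroacetoacetate) | COC(=O)CC(=O)CCl | starting material
10 | methyl 4-[(6-methoxy-1-oxo-3-pentyl-1H-isochromen-8-yl)oxy]-3-oxobutanoate | CCCCCc1cc2cc(OC)cc(OCC(=O)CC(=O)OC)c2c(=O)o1 | intermediate
11 | methyl (2E)-4-[(6-methoxy-1-oxo-3-pentyl-1H-isochromen-8-yl)oxy]-3-(trimethylsilyloxy)but-2-enoate (drawn 2E; this geometry is not carried on, the bond becomes the central single bond of 12) | COC(=O)/C=C(/O[Si](C)(C)C)COc1cc(OC)cc2cc(CCCCC)oc(=O)c12 | intermediate (not isolated)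
12 | 6-methoxy-8-{[(1Z,3E)-4-methoxy-2,4-bis(trimethylsilyloxy)buta-1,3-dien-1-yl]oxy}-3-pentyl-1H-isochromen-1-one | CO/C(O[Si](C)(C)C)=C\C(O[Si](C)(C)C)=C\Oc1cc(OC)cc2cc(CCCCC)oc(=O)c12 | intermediate
13 | methyl oct-2-ynoate | CCCCCC#CC(=O)OC | starting material
14 | methyl rac-(3R,6R)-6-methoxy-3-[(6-methoxy-1-oxo-3-pentyl-1H-isochromen-8-yl)oxy]-2-pentyl-4,6-bis(trimethylsilyloxy)cyclohexa-1,4-diene-1-carboxylate (racemic; 3-aryloxy and 6-silyloxy groups cis; one enantiomer drawn) | COC(=O)C1=C(CCCCC)[C@@H](Oc2cc(OC)cc3cc(CCCCC)oc(=O)c23)C(O[Si](C)(C)C)=C[C@@]1(OC)O[Si](C)(C)C | intermediate (not isolated)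
15 | methyl 2,4-dihydroxy-5-[(6-methoxy-1-oxo-3-pentyl-1H-isochromen-8-yl)oxy]-6-pentylbenzoate | CCCCCc1cc2cc(OC)cc(Oc3c(O)cc(O)c(C(=O)OC)c3CCCCC)c2c(=O)o1 | intermediate
16 | 2,4-dihydroxy-5-[(6-hydroxy-1-oxo-3-pentyl-1H-isochromen-8-yl)oxy]-6-pentylbenzoic acid | CCCCCc1cc2cc(O)cc(Oc3c(O)cc(O)c(C(=O)O)c3CCCCC)c2c(=O)o1 | target

## Step count and least certain steps

Total step count: 9. Longest linear sequence: 8 steps (steps 1 and 3 to 9); step 2 is a one-step branch.

**Step 8 (key step).** The β-alkyl ynoate is a sluggish dienophile, and bond formation joins two substituted carbons, one bearing the bulky aryloxy group and one the pentyl group. The most likely failure is that cycloaddition is slower than thermal degradation of the diene, through silyl migration or protodesilylation back to the keto ester. The fallback sets out from 12 and comes back at 15. The dienophile is replaced by the isomeric allenic ester methyl octa-2,3-dienoate F1, made from 3 with Ph3P=CHCO2Me and Et3N in CH2Cl2 by way of the ketene. Allenic esters react with silyloxydienes at their conjugated double bond at lower temperature, with the nucleophilic diene terminus bonding to the central allene carbon, which gives the same regiochemistry. The expected adduct is methyl 2-methoxy-5-[(6-methoxy-1-oxo-3-pentyl-1H-isochromen-8-yl)oxy]-6-pentylidene-2,4-bis(trimethylsilyloxy)cyclohex-3-ene-1-carboxylate F2 (racemic; endo isomer expected, with ester, aryloxy and 2-silyloxy groups cis and an E pentylidene group; all isomers converge). On the same acidic work-up F2 should lose methanol across C1'–C2', shift the exocyclic double bond into the ring and desilylate to 15.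

**Step 7.** The second silylation may stop at 11, or the diene may be lost by hydrolysis during handling, because deprotonation at the aryloxymethylene group under amine conditions is the less certain half of the double enolisation. The fallback sets out from 10 and comes back at 12. Enoate 11 is made and isolated with Me3SiCl and Et3N, then deprotonated kinetically with LiN(iPr)2 in THF at −78 °C, and the lithium dienolate is trapped with Me3SiCl. This is the classical hard-enolisation route to such dienes, and the hindered amide base should not add to the lactone at that temperature. This fallback makes no compound outside the list (F0).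

**Step 6.** Self-condensation of the enolate of 9 may outpace O-alkylation by the chelated, weakly nucleophilic phenoxide of 8. The fallback sets out from 8 and comes back at 10. The phenol is alkylated with commercial methyl (2E)-4-bromo-3-methoxybut-2-enoate (K2CO3, acetone, reflux), a reagent with no acidic methylene group, to give methyl (2E)-3-methoxy-4-[(6-methoxy-1-oxo-3-pentyl-1H-isochromen-8-yl)oxy]but-2-enoate F3. The enol ether of F3 is then hydrolysed with aqueous HCl in THF to 10.

**Step 9.** Cleavage of the hindered, chelated methyl ester may lag behind cleavage of the aryl methyl ether, and forcing it risks decarboxylation of the resorcylic acid under the acidic boron conditions. The fallback sets out from 12 and comes back at 16. The cycloaddition is run with benzyl oct-2-ynoate F4 (from commercial oct-2-ynoic acid, benzyl bromide and K2CO3 in DMF) in place of 13. It passes through benzyl rac-(3R,6R)-6-methoxy-3-[(6-methoxy-1-oxo-3-pentyl-1H-isochromen-8-yl)oxy]-2-pentyl-4,6-bis(trimethylsilyloxy)cyclohexa-1,4-diene-1-carboxylate F5 to benzyl 2,4-dihydroxy-5-[(6-methoxy-1-oxo-3-pentyl-1H-isochromen-8-yl)oxy]-6-pentylbenzoate F6. BBr3 removes a benzyl ester already at low temperature by an ionising pathway, so the conditions of the last step are then set only by the aryl methyl ether, and F6 should give 16.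

## Further compounds

F1 | step 8 | methyl octa-2,3-dienoate (racemic, axially chiral) | CCCCC=C=CC(=O)OC
F2 | step 8 | methyl 2-methoxy-5-[(6-methoxy-1-oxo-3-pentyl-1H-isochromen-8-yl)oxy]-6-[(E)-pentylidene]-2,4-bis(trimethylsilyloxy)cyclohex-3-ene-1-carboxylate (racemic; expected endo isomer, ester, 5-aryloxy and 2-silyloxy cis) | CCCC/C=C1/[C@@H](Oc2cc(OC)cc3cc(CCCCC)oc(=O)c23)C(O[Si](C)(C)C)=C[C@@](OC)(O[Si](C)(C)C)[C@H]1C(=O)OC
F0 | step 7 | none | none
F3 | step 6 | methyl (2E)-3-methoxy-4-[(6-methoxy-1-oxo-3-pentyl-1H-isochromen-8-yl)oxy]but-2-enoate | COC(=O)/C=C(/OC)COc1cc(OC)cc2cc(CCCCC)oc(=O)c12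
F4 | step 9 | benzyl oct-2-ynoate | CCCCCC#CC(=O)OCc1ccccc1
F5 | step 9 | benzyl rac-(3R,6R)-6-methoxy-3-[(6-methoxy-1-oxo-3-pentyl-1H-isochromen-8-yl)oxy]-2-pentyl-4,6-bis(trimethylsilyloxy)cyclohexa-1,4-diene-1-carboxylate (racemic; 3-aryloxy and 6-silyloxy cis) | O=C(OCc1ccccc1)C1=C(CCCCC)[C@@H](Oc2cc(OC)cc3cc(CCCCC)oc(=O)c23)C(O[Si](C)(C)C)=C[C@@]1(OC)O[Si](C)(C)C
F6 | step 9 | benzyl 2,4-dihydroxy-5-[(6-methoxy-1-oxo-3-pentyl-1H-isochromen-8-yl)oxy]-6-pentylbenzoate | CCCCCc1cc2cc(OC)cc(Oc3c(O)cc(O)c(C(=O)OCc4ccccc4)c3CCCCC)c2c(=O)o1
A1 | alternative 1 | methyl 5-[5-methoxy-2-(methoxycarbonyl)-3-(2-methoxy-2-oxoethyl)phenoxy]-2,4-dimethoxy-6-pentylbenzoate | COC(=O)Cc1cc(OC)cc(Oc2c(OC)cc(OC)c(C(=O)OC)c2CCCCC)c1C(=O)OC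
A2 | alternative 1 | methyl 2,4-dimethoxy-5-{5-methoxy-3-[(trifluoromethanesulfonyl)oxy]-2-(trimethylsilyl)phenoxy}-6-pentylbenzoate | COC(=O)c1c(OC)cc(OC)c(Oc2cc(OC)cc(OS(=O)(=O)C(F)(F)F)c2[Si](C)(C)C)c1CCCCC
A3 | alternative 1 | dimethyl malonate | COC(=O)CC(=O)OC
A4 | alternative 2 | methyl 5-[3-(hept-1-yn-1-yl)-5-methoxy-2-(methoxycarbonyl)phenoxy]-2,4-dihydroxy-6-pentylbenzoate | CCCCCC#Cc1cc(OC)cc(Oc2c(O)cc(O)c(C(=O)OC)c2CCCCC)c1C(=O)OC
A5 | alternative 2 | methyl 2-(hept-1-yn-1-yl)-4-methoxy-6-{[(3Z)-2-oxonon-3-en-3-yl]oxy}benzoate | CCCCCC#Cc1cc(OC)cc(O/C(=C\CCCCC)C(C)=O)c1C(=O)OC
A6 | alternative 3 | methyl 2,4-dimethoxy-5-[(6-methoxy-1-oxo-3-pentyl-1H-isochromen-8-yl)oxy]-6-pentylbenzoate | CCCCCc1cc2cc(OC)cc(Oc3c(OC)cc(OC)c(C(=O)OC)c3CCCCC)c2c(=O)o1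
A7 | alternative 3 | methyl 5-[(2,5-dioxo-7-pentyl-2H,5H-pyrano[4,3-b]pyran-4-yl)oxy]-2,4-dimethoxy-6-pentylbenzoate | CCCCCc1cc2oc(=O)cc(Oc3c(OC)cc(OC)c(C(=O)OC)c3CCCCC)c2c(=O)o1
A8 | alternative 3 | 1,1-dimethoxyethene | C=C(OC)OC
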